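**Plan**
Retrosynthesis: after the nine phenols are unmasked, the stilbene is cut at the bond between benzofuran C4 and its vinyl CH; each dihydrobenzofuran is then cut at C2–C3, and the benzofuran at C3–C3a and C2–aryl.
Enabling feature: benzofuran C4–H is meta to the C6 oxygen with C5 between them, so a carboxyl parked on C5 has C4 as its only free ortho C–H. It steers rhodium to C4 for an oxidative C–H/C–H union with the terminal vinyl carbon of the styrene (two carbons of like polarity) and then leaves as CO2.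
Forward: the benzofuran acid 7 is made by etherification, cyclodehydration and C2 arylation. Dihydrobenzofuran ring 2 (fused to ring B) and then ring 1 (the one that carries the vinyl group) are closed by Rh-carbene 1,5 C–H insertions of nitrile-derived hydrazones; vinylation, union and demethylation follow.
Stereochemistry: C3 of each dihydrobenzofuran comes from the chiral dirhodium catalyst (opposite enantiomers for the two rings), C2 from acid equilibration to trans, and the E alkene from syn insertion and syn β-hydride elimination.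

Key step: step 16

Assumption: Rh2(S-PTAD)4 (dirhodium tetrakis[(S)-1-adamantyl(phthalimido)acetate]) is taken to give the 3S ring and Rh2(R-PTAD)4 the 3R ring in the carbene insertions; if the sense proves opposite, the two catalyst enantiomers are exchanged.

**Route**

Step 1
Reactants: 1 methyl 4-hydroxy-2-methoxybenzoate; 2 2-bromo-1-(3,5-dimethoxyphenyl)ethan-1-one
Product: 3 methyl 4-[2-(3,5-dimethoxyphenyl)-2-oxoethoxy]-2-methoxybenzoate
Conditions: K2CO3, acetone, reflux
Reagents that add atoms: none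
Why: Williamson etherification, in which the phenoxide of 1 displaces the primary bromide of the α-bromoketone.

Step 2
Reactants: 3 methyl 4-[2-(3,5-dimethoxyphenyl)-2-oxoethoxy]-2-methoxybenzoate
Product: 4 methyl 3-(3,5-dimethoxyphenyl)-6-methoxy-1-benzofuran-5-carboxylate
Conditions: Bi(OTf)3 (10 mol%), 1,2-dichloroethane, reflux
Reagents that add atoms: none
Why: Lewis-acid cyclodehydration of an α-aryloxy ketone (intramolecular Friedel–Crafts hydroxyalkylation, then loss of water) should close onto the ring carbon para to the 2-methoxy group and ortho to the ether oxygen, giving the 3-aryl benzofuran with the ester at C5 and OMe at C6.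

Step 3
Reactants: 4 methyl 3-(3,5-dimethoxyphenyl)-6-methoxy-1-benzofuran-5-carboxylate; 5 4-bromoanisole
Product: 6 methyl 3-(3,5-dimethoxyphenyl)-6-methoxy-2-(4-methoxyphenyl)-1-benzofuran-5-carboxylate
Conditions: Pd(OAc)2 (5 mol%), PCy3·HBF4 (10 mol%), PivOH (30 mol%), K2CO3, DMA, 110 °C
Reagents that add atoms: none
Why: Direct C–H arylation by concerted metalation–deprotonation at C2, the only free furan position, with the aryl bromide.

Step 4
Reactants: 6 methyl 3-(3,5-dimethoxyphenyl)-6-methoxy-2-(4-methoxyphenyl)-1-benzofuran-5-carboxylate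
Product: 7 3-(3,5-dimethoxyphenyl)-6-methoxy-2-(4-methoxyphenyl)-1-benzofuran-5-carboxylic acid
Conditions: LiOH·H2O, THF/MeOH/H2O, 60 °C; then 1 M HCl
Reagents that add atoms: lithium hydroxide, [Li+].[OH-]
Why: Ester saponification; the acid is the directing and later traceless group for the union.

Step 5
Reactants: 8 2-bromo-4,6-dimethoxybenzaldehyde
Product: 9 2-bromo-6-hydroxy-4-methoxybenzaldehyde
Conditions: BCl3 (1.2 equiv), CH2Cl2, −78 → 0 °C; then H2O
Reagents that add atoms: none
Why: Chelation-controlled mono-demethylation, in which BCl3 bound to the aldehyde oxygen cleaves only the ortho methyl ether and so differentiates the two oxygens of ring B.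

Step 6
Reactants: 9 2-bromo-6-hydroxy-4-methoxybenzaldehyde
Product: 11 2-bromo-6-hydroxy-4-methoxybenzonitrile, via aldoxime 10 (not isolated)
Conditions: NH2OH·HCl, DMSO, 100 °C
Reagents that add atoms: hydroxylamine hydrochloride, Cl.NO
Why: One-pot aldehyde-to-nitrile conversion by oxime formation and thermal dehydration in DMSO, which tolerates the free phenol.

Step 7
Reactants: 11 2-bromo-6-hydroxy-4-methoxybenzonitrile; 12 4-methoxybenzyl chloride
Product: 13 2-bromo-4-methoxy-6-[(4-methoxybenzyl)oxy]benzonitrile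
Conditions: K2CO3, n-Bu4NI (10 mol%), DMF, 50 °C
Reagents that add atoms: none
Why: Williamson etherification of the acidic cyanophenol installs the benzylic CH2 that the carbene will later insert into.

Step 8
Reactants: 13 2-bromo-4-methoxy-6-[(4-methoxybenzyl)oxy]benzonitrile; 14 3,5-dimethoxyphenylmagnesium chloride
Product: 16 {2-bromo-4-methoxy-6-[(4-methoxybenzyl)oxy]phenyl}(3,5-dimethoxyphenyl)methanone hydrazone, via ketimine 15 (not isolated)
Conditions: THF, 0 → 60 °C; MeOH, 0 °C; then N2H4·H2O, EtOH, 70 °C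
Reagents that add atoms: hydrazine monohydrate, NN.O
Why: Grignard addition to the nitrile gives the N–H ketimine after methanol quench and transimination with hydrazine gives the hydrazone, which avoids condensation at a di-ortho-substituted diaryl ketone carbonyl.

Step 9
Reactants: 16 {2-bromo-4-methoxy-6-[(4-methoxybenzyl)oxy]phenyl}(3,5-dimethoxyphenyl)methanone hydrazone
Product: 18 (2R,3S)-4-bromo-3-(3,5-dimethoxyphenyl)-6-methoxy-2-(4-methoxyphenyl)-2,3-dihydro-1-benzofuran (cis), via diaryldiazomethane 17 (not isolated)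
Conditions: MnO2, CH2Cl2, 0 °C, filter; then Rh2(S-PTAD)4 (1 mol%), CH2Cl2, 0 °C → rt
Reagents that add atoms: none
Why: MnO2 dehydrogenates the hydrazone to the diazo compound and the chiral dirhodium carboxylate turns it into a donor/donor carbene that inserts into the benzylic ether C–H in a 1,5 sense (intramolecular carbene C–H insertion); the concerted syn insertion should give the cis-2,3-diaryl ring and the catalyst pocket should set C3 as S.

Step 10
Reactants: 18 (2R,3S)-4-bromo-3-(3,5-dimethoxyphenyl)-6-methoxy-2-(4-methoxyphenyl)-2,3-dihydro-1-benzofuran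
Product: 19 (2S,3S)-4-bromo-3-(3,5-dimethoxyphenyl)-6-methoxy-2-(4-methoxyphenyl)-2,3-dihydro-1-benzofuran (trans)
Conditions: TFA, CH2Cl2, 0 °C → rt
Reagents that add atoms: none
Why: Acid-mediated epimerisation, in which reversible heterolysis of the C2–O bond to the 4-methoxybenzylic cation and reclosure under thermodynamic control should give the trans ring while C3, which has no exchange pathway, keeps its configuration.

Step 11
Reactants: 20 5-chloro-2-hydroxybenzonitrile; 12 4-methoxybenzyl chloride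
Product: 21 5-chloro-2-[(4-methoxybenzyl)oxy]benzonitrile
Conditions: K2CO3, DMF, 50 °C
Reagents that add atoms: none
Why: Williamson etherification of the cyanophenol.

Step 12
Reactants: 19 (2S,3S)-4-bromo-3-(3,5-dimethoxyphenyl)-6-methoxy-2-(4-methoxyphenyl)-2,3-dihydro-1-benzofuran; 21 5-chloro-2-[(4-methoxybenzyl)oxy]benzonitrile
Product: 24 {5-chloro-2-[(4-methoxybenzyl)oxy]phenyl}[(2S,3S)-3-(3,5-dimethoxyphenyl)-6-methoxy-2-(4-methoxyphenyl)-2,3-dihydro-1-benzofuran-4-yl]methanone hydrazone, via aryllithium 22 (not isolated), via ketimine 23 (not isolated)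
Conditions: n-BuLi (1.05 equiv), THF, −78 °C; 21, −78 → 0 °C; MeOH; then N2H4·H2O, EtOH, 60 °C
Reagents that add atoms: hydrazine monohydrate, NN.O
Why: Bromine–lithium exchange is faster than any deprotonation at −78 °C, the aryllithium adds to the nitrile while the aryl chloride stays inert, and transimination of the N–H ketimine with hydrazine gives the hydrazone without touching the ring 2 stereocentres.

Step 13
Reactants: 24 the hydrazone from step 12
Product: 26 (2S,3R)-5-chloro-3-[(2S,3S)-3-(3,5-dimethoxyphenyl)-6-methoxy-2-(4-methoxyphenyl)-2,3-dihydro-1-benzofuran-4-yl]-2-(4-methoxyphenyl)-2,3-dihydro-1-benzofuran (ring 1 cis), via diaryldiazomethane 25 (not isolated)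
Conditions: MnO2, CH2Cl2, 0 °C, filter; then Rh2(R-PTAD)4 (1 mol%), CH2Cl2, 0 °C → rt
Reagents that add atoms: none
Why: Hydrazone oxidation and Rh-carbene 1,5 C–H insertion as in step 9; the enantiomeric catalyst should set C3 of ring 1 as R under catalyst control with the aryl groups cis, and insertion into C2–H of ring 2 is excluded because it would put an arene carbon at a bridgehead.

Step 14
Reactants: 26 the ring 1 cis chloride from step 13
Product: 27 (2R,3R)-5-chloro-3-[(2S,3S)-3-(3,5-dimethoxyphenyl)-6-methoxy-2-(4-methoxyphenyl)-2,3-dihydro-1-benzofuran-4-yl]-2-(4-methoxyphenyl)-2,3-dihydro-1-benzofuran (both rings trans)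
Conditions: TFA, CH2Cl2, 0 °C → rt
Reagents that add atoms: none
Why: Acid-mediated C2 epimerisation of ring 1 through the 4-methoxybenzylic cation to the thermodynamic trans isomer; ring 2 is already trans and both C3 centres are untouched.

Step 15
Reactants: 27 the trans,trans chloride from step 14; 28 4,4,5,5-tetramethyl-2-vinyl-1,3,2-dioxaborolane
Product: 29 (2R,3R)-5-ethenyl-3-[(2S,3S)-3-(3,5-dimethoxyphenyl)-6-methoxy-2-(4-methoxyphenyl)-2,3-dihydro-1-benzofuran-4-yl]-2-(4-methoxyphenyl)-2,3-dihydro-1-benzofuran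
Conditions: Pd(OAc)2 (5 mol%), SPhos (10 mol%), K3PO4, dioxane/H2O, 100 °C
Reagents that add atoms: none
Why: Suzuki–Miyaura coupling of the electron-rich aryl chloride with the vinylboronate using an electron-rich biaryl phosphine; it follows the acid step because the 4-alkoxystyrene would not survive TFA.

Step 16
Reactants: 7 3-(3,5-dimethoxyphenyl)-6-methoxy-2-(4-methoxyphenyl)-1-benzofuran-5-carboxylic acid (1.5 equiv); 29 the styrene from step 15
Product: 31 3-(3,5-dimethoxyphenyl)-6-methoxy-2-(4-methoxyphenyl)-4-[(E)-2-{(2R,3R)-3-[(2S,3S)-3-(3,5-dimethoxyphenyl)-6-methoxy-2-(4-methoxyphenyl)-2,3-dihydro-1-benzofuran-4-yl]-2-(4-methoxyphenyl)-2,3-dihydro-1-benzofuran-5-yl}ethenyl]-1-benzofuran (nonamethyl ether of the target), via styryl acid 30 (not isolated)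
Conditions: [Cp*RhCl2]2 (5 mol%), AgOAc (2.5 equiv), DMAc, 120 °C; then K2CO3 (15 mol%), 140 °C
Reagents that add atoms: none
Why: The carboxylate of 7 binds Cp*Rh (trivalent rhodium) and carboxylate-assisted concerted metalation–deprotonation gives a five-membered rhodacycle at C4, after which 1,2-migratory insertion of the terminal vinyl group of 29 (aryl to the CH2 carbon) and syn β-hydride elimination give the E-styryl acid 30 and monovalent rhodium, which AgOAc reoxidises. The closest known reaction type is the rhodium-catalysed carboxyl-directed ortho-olefination of 2-alkoxybenzoic acids with styrenes followed by decarboxylation, a directed Fujiwara–Moritani (dehydrogenative Heck) coupling of two C–H carbons of like polarity. No ring is closed and no stereocentre is created; the only new stereochemical element, the E double bond, follows from syn insertion and syn elimination with the two aryl groups anti. Silver-mediated protodecarboxylation of the 2-methoxy-6-alkenylbenzoate at 140 °C then removes the helper as CO2 and leaves C5–H. The step needs site selectivity for C4 over the electronically preferred C7 and the many other electron-rich C–H bonds, which chelation to the C5 carboxylate secures, and mono-olefination, which the single free ortho position secures (C6 carries OMe). The four stereocentres of 29 are spectators because no strong acid or base is present.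

Step 17
Reactants: 31 the nonamethyl ether from step 16
Product: 32 2-(4-hydroxyphenyl)-3-(3,5-dihydroxyphenyl)-4-[(E)-2-{(2R,3R)-2-(4-hydroxyphenyl)-3-[(2S,3S)-6-hydroxy-2-(4-hydroxyphenyl)-3-(3,5-dihydroxyphenyl)-2,3-dihydro-1-benzofuran-4-yl]-2,3-dihydro-1-benzofuran-5-yl}ethenyl]-1-benzofuran-6-ol (CNP0135983.1)
Conditions: BBr3 (excess), CH2Cl2, −78 °C → rt; then MeOH/H2O
Reagents that add atoms: none
Why: Lewis-acid cleavage of the nine aryl methyl ethers; both dihydrobenzofurans are already the thermodynamic trans isomers, so any reversible C2–O ionisation should return the same configuration.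

**Compound list**

1 | methyl 4-hydroxy-2-methoxybenzoate | COC(=O)c1ccc(O)cc1OC | starting material
2 | 2-bromo-1-(3,5-dimethoxyphenyl)ethan-1-one | COc1cc(OC)cc(c1)C(=O)CBr | starting material
3 | methyl 4-[2-(3,5-dimethoxyphenyl)-2-oxoethoxy]-2-methoxybenzoate | COC(=O)c1ccc(OCC(=O)c2cc(OC)cc(OC)c2)cc1OC | intermediate
4 | methyl 3-(3,5-dimethoxyphenyl)-6-methoxy-1-benzofuran-5-carboxylate | COC(=O)c1cc2c(cc1OC)occ2-c1cc(OC)cc(OC)c1 | intermediate
5 | 4-bromoanisole | COc1ccc(Br)cc1 | starting material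
6 | methyl 3-(3,5-dimethoxyphenyl)-6-methoxy-2-(4-methoxyphenyl)-1-benzofuran-5-carboxylate | COC(=O)c1cc2c(cc1OC)oc(-c1ccc(OC)cc1)c2-c1cc(OC)cc(OC)c1 | intermediate
7 | 3-(3,5-dimethoxyphenyl)-6-methoxy-2-(4-methoxyphenyl)-1-benzofuran-5-carboxylic acid | OC(=O)c1cc2c(cc1OC)oc(-c1ccc(OC)cc1)c2-c1cc(OC)cc(OC)c1 | intermediate
8 | 2-bromo-4,6-dimethoxybenzaldehyde | COc1cc(Br)c(C=O)c(OC)c1 | starting material
9 | 2-bromo-6-hydroxy-4-methoxybenzaldehyde | COc1cc(O)c(C=O)c(Br)c1 | intermediate
10 | 2-bromo-6-hydroxy-4-methoxybenzaldehyde oxime | COc1cc(O)c(C=NO)c(Br)c1 | intermediate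
11 | 2-bromo-6-hydroxy-4-methoxybenzonitrile | COc1cc(O)c(C#N)c(Br)c1 | intermediate
12 | 4-methoxybenzyl chloride | COc1ccc(CCl)cc1 | starting material
13 | 2-bromo-4-methoxy-6-[(4-methoxybenzyl)oxy]benzonitrile | COc1ccc(COc2cc(OC)cc(Br)c2C#N)cc1 | intermediate
14 | 3,5-dimethoxyphenylmagnesium chloride | COc1cc(OC)cc([Mg]Cl)c1 | starting material
15 | {2-bromo-4-methoxy-6-[(4-methoxybenzyl)oxy]phenyl}(3,5-dimethoxyphenyl)methanimine | N=C(c1cc(OC)cc(OC)c1)c1c(Br)cc(OC)cc1OCc1ccc(OC)cc1 | intermediate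
16 | {2-bromo-4-methoxy-6-[(4-methoxybenzyl)oxy]phenyl}(3,5-dimethoxyphenyl)methanone hydrazone | NN=C(c1cc(OC)cc(OC)c1)c1c(Br)cc(OC)cc1OCc1ccc(OC)cc1 | intermediate
17 | {2-bromo-4-methoxy-6-[(4-methoxybenzyl)oxy]phenyl}(3,5-dimethoxyphenyl)diazomethane | [N-]=[N+]=C(c1cc(OC)cc(OC)c1)c1c(Br)cc(OC)cc1OCc1ccc(OC)cc1 | intermediate
18 | (2R,3S)-4-bromo-3-(3,5-dimethoxyphenyl)-6-methoxy-2-(4-methoxyphenyl)-2,3-dihydro-1-benzofuran (cis) | Brc1cc(OC)cc2c1[C@H](c1cc(OC)cc(OC)c1)[C@H](c1ccc(OC)cc1)O2 | intermediate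
19 | (2S,3S)-4-bromo-3-(3,5-dimethoxyphenyl)-6-methoxy-2-(4-methoxyphenyl)-2,3-dihydro-1-benzofuran (trans) | Brc1cc(OC)cc2c1[C@H](c1cc(OC)cc(OC)c1)[C@@H](c1ccc(OC)cc1)O2 | intermediate
20 | 5-chloro-2-hydroxybenzonitrile | N#Cc1cc(Cl)ccc1O | starting material
21 | 5-chloro-2-[(4-methoxybenzyl)oxy]benzonitrile | N#Cc1cc(Cl)ccc1OCc1ccc(OC)cc1 | intermediate
22 | [(2S,3S)-3-(3,5-dimethoxyphenyl)-6-methoxy-2-(4-methoxyphenyl)-2,3-dihydro-1-benzofuran-4-yl]lithium | [Li]c1cc(OC)cc2c1[C@H](c1cc(OC)cc(OC)c1)[C@@H](c1ccc(OC)cc1)O2 | intermediate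
23 | {5-chloro-2-[(4-methoxybenzyl)oxy]phenyl}[(2S,3S)-3-(3,5-dimethoxyphenyl)-6-methoxy-2-(4-methoxyphenyl)-2,3-dihydro-1-benzofuran-4-yl]methanimine | N=C(c1cc(Cl)ccc1OCc1ccc(OC)cc1)c1cc(OC)cc2c1[C@H](c1cc(OC)cc(OC)c1)[C@@H](c1ccc(OC)cc1)O2 | intermediate
24 | hydrazone of the corresponding ketone of 23 | NN=C(c1cc(Cl)ccc1OCc1ccc(OC)cc1)c1cc(OC)cc2c1[C@H](c1cc(OC)cc(OC)c1)[C@@H](c1ccc(OC)cc1)O2 | intermediate
25 | diazo compound from 24 | [N-]=[N+]=C(c1cc(Cl)ccc1OCc1ccc(OC)cc1)c1cc(OC)cc2c1[C@H](c1cc(OC)cc(OC)c1)[C@@H](c1ccc(OC)cc1)O2 | intermediate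
26 | (2S,3R)-5-chloro-3-[(2S,3S)-3-(3,5-dimethoxyphenyl)-6-methoxy-2-(4-methoxyphenyl)-2,3-dihydro-1-benzofuran-4-yl]-2-(4-methoxyphenyl)-2,3-dihydro-1-benzofuran (ring 1 cis) | Clc1ccc2c(c1)[C@@H](c1cc(OC)cc3c1[C@H](c1cc(OC)cc(OC)c1)[C@@H](c1ccc(OC)cc1)O3)[C@@H](c1ccc(OC)cc1)O2 | intermediate
27 | (2R,3R)-5-chloro-3-[(2S,3S)-3-(3,5-dimethoxyphenyl)-6-methoxy-2-(4-methoxyphenyl)-2,3-dihydro-1-benzofuran-4-yl]-2-(4-methoxyphenyl)-2,3-dihydro-1-benzofuran (both rings trans) | Clc1ccc2c(c1)[C@@H](c1cc(OC)cc3c1[C@H](c1cc(OC)cc(OC)c1)[C@@H](c1ccc(OC)cc1)O3)[C@H](c1ccc(OC)cc1)O2 | intermediate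
28 | 4,4,5,5-tetramethyl-2-vinyl-1,3,2-dioxaborolane | C=CB1OC(C)(C)C(C)(C)O1 | starting material
29 | (2R,3R)-5-ethenyl-3-[(2S,3S)-3-(3,5-dimethoxyphenyl)-6-methoxy-2-(4-methoxyphenyl)-2,3-dihydro-1-benzofuran-4-yl]-2-(4-methoxyphenyl)-2,3-dihydro-1-benzofuran | C=Cc1ccc2c(c1)[C@@H](c1cc(OC)cc3c1[C@H](c1cc(OC)cc(OC)c1)[C@@H](c1ccc(OC)cc1)O3)[C@H](c1ccc(OC)cc1)O2 | intermediate
30 | 5-carboxylic acid of 31 (4-styryl-benzofuran-5-carboxylic acid) | COc1ccc(-c2oc3cc(OC)c(C(=O)O)c(/C=C/c4ccc5c(c4)[C@@H](c4cc(OC)cc6c4[C@H](c4cc(OC)cc(OC)c4)[C@@H](c4ccc(OC)cc4)O6)[C@H](c4ccc(OC)cc4)O5)c3c2-c2cc(OC)cc(OC)c2)cc1 | intermediate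
31 | nonamethyl ether of the target | COc1ccc(-c2oc3cc(OC)cc(/C=C/c4ccc5c(c4)[C@@H](c4cc(OC)cc6c4[C@H](c4cc(OC)cc(OC)c4)[C@@H](c4ccc(OC)cc4)O6)[C@H](c4ccc(OC)cc4)O5)c3c2-c2cc(OC)cc(OC)c2)cc1 | intermediate
32 | CNP0135983.1 | Oc1ccc(-c2oc3cc(O)cc(/C=C/c4ccc5c(c4)[C@@H](c4cc(O)cc6c4[C@H](c4cc(O)cc(O)c4)[C@@H](c4ccc(O)cc4)O6)[C@H](c4ccc(O)cc4)O5)c3c2-c2cc(O)cc(O)c2)cc1 | target

**Totals and risks**

Total step count: 17. Longest linear sequence: 12 steps (steps 5–10 and 12–17, from 8 to 32).

1. Step 16. What may go wrong: slow rhodation of C4–H, which is flanked by the ring fusion and sits next to the twisted C3 aryl group; lactonisation of the ortho-styryl acid onto the electron-rich alkene; incomplete protodecarboxylation. Fallback: the stilbene is closed at its other aryl–vinyl bond by a Mizoroki–Heck reaction, setting out from 2 and returning at 31. Etherification of commercial methyl 3-hydroxy-5-methoxybenzoate with 2 (K2CO3, acetone) should give methyl 3-[2-(3,5-dimethoxyphenyl)-2-oxoethoxy]-5-methoxybenzoate F1. Bi(OTf)3 cyclodehydration para to OMe should give methyl 3-(3,5-dimethoxyphenyl)-6-methoxy-1-benzofuran-4-carboxylate F2, and direct C2 arylation with 5 should give methyl 3-(3,5-dimethoxyphenyl)-6-methoxy-2-(4-methoxyphenyl)-1-benzofuran-4-carboxylate F3. LiAlH4 reduction should give [3-(3,5-dimethoxyphenyl)-6-methoxy-2-(4-methoxyphenyl)-1-benzofuran-4-yl]methanol F4, MnO2 oxidation the 4-carbaldehyde F5, and Wittig methylenation (Ph3PCH3Br, KOt-Bu) 4-ethenyl-3-(3,5-dimethoxyphenyl)-6-methoxy-2-(4-methoxyphenyl)-1-benzofuran F6. Heck coupling of F6 with aryl chloride 27 (Pd2(dba)3, P(t-Bu)3, Cs2CO3, dioxane, 110 °C) should then give 31.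

2. Step 9. What may go wrong: slow insertion and eroded facial or cis selectivity at a carbene flanked by bromine and the ether on the same ring, with azine formation or carbene dimerisation taking over. Fallback: a racemic ortho-quinone methide route with resolution, setting out from 9 and returning at 19. Addition of 14 (2.2 equiv) to 9 should give (2-bromo-6-hydroxy-4-methoxyphenyl)(3,5-dimethoxyphenyl)methanol F7. Sodium 4-methylbenzenesulfinate in formic acid should give 3-bromo-2-[(3,5-dimethoxyphenyl)(4-methylbenzenesulfonyl)methyl]-5-methoxyphenol F8. Cs2CO3 with (4-methoxybenzyl)dimethylsulfonium bromide should generate the ortho-quinone methide and the sulfur ylide, whose (4+1) annulation gives the racemic trans ring, that is 19 together with its enantiomer (2R,3R)-4-bromo-3-(3,5-dimethoxyphenyl)-6-methoxy-2-(4-methoxyphenyl)-2,3-dihydro-1-benzofuran F9. Preparative chiral supercritical-fluid chromatography then gives 19.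

3. Step 17. What may go wrong: acid-promoted opening of the dihydrobenzofuran rings or Friedel–Crafts closure of an electron-rich ring onto the stilbene during the ninefold ether cleavage, and incomplete cleavage. Fallback: from 31, nucleophilic demethylation under basic conditions (excess NaSEt, DMF, 130 °C), in which thiolate attacks the methyl carbons and no carbocation can form, should return 32 directly; this fallback makes no new compound (F0).

**Further compounds**

F1 | step 16 | methyl 3-[2-(3,5-dimethoxyphenyl)-2-oxoethoxy]-5-methoxybenzoate | COC(=O)c1cc(OC)cc(OCC(=O)c2cc(OC)cc(OC)c2)c1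
F2 | step 16 | methyl 3-(3,5-dimethoxyphenyl)-6-methoxy-1-benzofuran-4-carboxylate | COC(=O)c1cc(OC)cc2occ(-c3cc(OC)cc(OC)c3)c12
F3 | step 16 | methyl 3-(3,5-dimethoxyphenyl)-6-methoxy-2-(4-methoxyphenyl)-1-benzofuran-4-carboxylate | COC(=O)c1cc(OC)cc2oc(-c3ccc(OC)cc3)c(-c3cc(OC)cc(OC)c3)c12
F4 | step 16 | [3-(3,5-dimethoxyphenyl)-6-methoxy-2-(4-methoxyphenyl)-1-benzofuran-4-yl]methanol | OCc1cc(OC)cc2oc(-c3ccc(OC)cc3)c(-c3cc(OC)cc(OC)c3)c12
F5 | step 16 | 3-(3,5-dimethoxyphenyl)-6-methoxy-2-(4-methoxyphenyl)-1-benzofuran-4-carbaldehyde | O=Cc1cc(OC)cc2oc(-c3ccc(OC)cc3)c(-c3cc(OC)cc(OC)c3)c12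
F6 | step 16 | 4-ethenyl-3-(3,5-dimethoxyphenyl)-6-methoxy-2-(4-methoxyphenyl)-1-benzofuran | C=Cc1cc(OC)cc2oc(-c3ccc(OC)cc3)c(-c3cc(OC)cc(OC)c3)c12
F7 | step 9 | (2-bromo-6-hydroxy-4-methoxyphenyl)(3,5-dimethoxyphenyl)methanol | OC(c1cc(OC)cc(OC)c1)c1c(Br)cc(OC)cc1O
F8 | step 9 | 3-bromo-2-[(3,5-dimethoxyphenyl)(4-methylbenzenesulfonyl)methyl]-5-methoxyphenol | Cc1ccc(cc1)S(=O)(=O)C(c1cc(OC)cc(OC)c1)c1c(Br)cc(OC)cc1O
F9 | step 9 | (2R,3R)-4-bromo-3-(3,5-dimethoxyphenyl)-6-methoxy-2-(4-methoxyphenyl)-2,3-dihydro-1-benzofuran | Brc1cc(OC)cc2c1[C@@H](c1cc(OC)cc(OC)c1)[C@H](c1ccc(OC)cc1)O2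
F0 | step 17 | none | none
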